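The disconnection that carries the route is the bond between C4 of the butenolide ring and the ipso carbon of the 4-hydroxyphenyl ring. The target is the enol (O–C3=C4) of a 2,3-dioxo lactone, so C4 is the acidic, nucleophilic carbon beside the masked C3 ketone. In one operation a palladium-catalysed enolate arylation joins the C4–H of 3-hydroxybutenolide 13, which already carries the C5 stereocentre and the prenylated benzyl group, to silyl-protected 4-bromophenol 14. Re-enolisation delivers the full skeleton at the final oxidation level with no halogen or protecting group on the lactone ring. C5 comes from (R)-epichlorohydrin, C2–C3 from a dithiane glyoxylate anion equivalent.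

Key step: step 7

Assumption: C5 of the butenolide in the given structure is (R), and compounds 1, 2, 5, 9 and 14 are taken as commercial.

Step 1
Reactants: 1 4-bromophenol; 2 prenyl bromide (1-bromo-3-methylbut-2-ene)
Product: 3 4-bromo-2-(3-methylbut-2-en-1-yl)phenol
Conditions: NaH, toluene, 0 °C → rt
Reagents that add atoms: none
Why: The sodium phenoxide reacts as a tight ion pair in a non-polar solvent at the ortho carbon (ortho C-allylation of a phenoxide, para position blocked by Br), and SN2 attack at the primary allylic carbon should give the linear prenyl group.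

Step 2
Reactants: 3 4-bromo-2-(3-methylbut-2-en-1-yl)phenol
Product: 4 [4-bromo-2-(3-methylbut-2-en-1-yl)phenoxy]triisopropylsilane
Conditions: TIPSCl, imidazole, DMF, rt
Reagents that add atoms: triisopropylsilyl chloride, CC(C)[Si](Cl)(C(C)C)C(C)C
Why: Imidazole-promoted silylation of a phenol; the bulky TIPS ether is chosen to survive the later Grignard, carbanion and hot phosphate steps.

Step 3
Reactants: 4 [4-bromo-2-(3-methylbut-2-en-1-yl)phenoxy]triisopropylsilane; 5 (R)-epichlorohydrin
Product: 7 (2R)-1-chloro-3-[3-(3-methylbut-2-en-1-yl)-4-(triisopropylsilyloxy)phenyl]propan-2-ol, via arylmagnesium bromide 6 (not isolated)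
Conditions: Mg, THF, 50 °C; then CuI (10 mol%), 5, −40 → −10 °C; aq. NH4Cl
Reagents that add atoms: none
Why: Grignard formation followed by copper-catalysed SN2 opening of the epoxide at its unsubstituted carbon (organocuprate epoxide opening) leaves the stereocentre of 5 untouched, so the chlorohydrin should be (R).

Step 4
Reactants: 7 (2R)-1-chloro-3-[3-(3-methylbut-2-en-1-yl)-4-(triisopropylsilyloxy)phenyl]propan-2-ol
Product: 8 (2R)-2-[3-(3-methylbut-2-en-1-yl)-4-(triisopropylsilyloxy)benzyl]oxirane
Conditions: NaH, THF, 0 °C → rt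
Reagents that add atoms: none
Why: Intramolecular Williamson etherification (3-exo-tet displacement of the primary chloride by the alkoxide) breaks no bond at the stereocentre and should give the (R)-epoxide.

Step 5
Reactants: 8 (2R)-2-[3-(3-methylbut-2-en-1-yl)-4-(triisopropylsilyloxy)benzyl]oxirane; 9 1,3-dithiane-2-carboxylic acid
Product: 12 (3R)-3-[3-(3-methylbut-2-en-1-yl)-4-(triisopropylsilyloxy)benzyl]-2-oxa-6,10-dithiaspiro[4.5]decan-1-one (spiro dithioketal of the 2,3-dioxo lactone), via dilithiated dithiane carboxylate 10 (not isolated), via hydroxy acid 11 (not isolated)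
Conditions: 9, LDA (2 equiv per 9), THF, −30 → 0 °C; then 8, DMPU, 0 °C → rt; 1 M HCl to pH 3; PPTS (cat.), toluene, 60 °C
Reagents that add atoms: none
Why: The carboxylic acid dianion of the dithiane is a glyoxylate anion equivalent that opens the terminal epoxide at CH2 (Creger-type dianion alkylation of an epoxide, stereocentre untouched), and the γ-hydroxy acid should lactonise under mild acid, helped by the gem-disubstituted dithiane carbon.

Step 6
Reactants: 12 (3R)-3-[3-(3-methylbut-2-en-1-yl)-4-(triisopropylsilyloxy)benzyl]-2-oxa-6,10-dithiaspiro[4.5]decan-1-one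
Product: 13 (5R)-3-hydroxy-5-[3-(3-methylbut-2-en-1-yl)-4-(triisopropylsilyloxy)benzyl]furan-2(5H)-one
Conditions: MeI, CaCO3, MeCN/H2O (4:1), 45 °C
Reagents that add atoms: water, O
Why: Alkylative hydrolysis of the dithioketal (S-methylation, then hydrolysis) unmasks the C3 ketone, which enolises towards C4 to the 3-hydroxybutenolide; the neutral, non-oxidising conditions should spare the prenyl alkene and the silyl ether.

Step 7
Reactants: 13 (5R)-3-hydroxy-5-[3-(3-methylbut-2-en-1-yl)-4-(triisopropylsilyloxy)benzyl]furan-2(5H)-one; 14 (4-bromophenoxy)triisopropylsilane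
Product: 15 (5R)-3-hydroxy-5-[3-(3-methylbut-2-en-1-yl)-4-(triisopropylsilyloxy)benzyl]-4-[4-(triisopropylsilyloxy)phenyl]furan-2(5H)-one
Conditions: Pd2(dba)3 (2.5 mol%), P(t-Bu)3·HBF4 (10 mol%), K3PO4, toluene, 100 °C
Reagents that add atoms: none
Why: Oxidative addition of Pd(0)/P(t-Bu)3 to 14 is followed by exchange of bromide for the potassium enolate of 13 (O–C3=C4, formed by K3PO4), isomerisation to the C4-bound palladium enolate and C–C reductive elimination, after which the 4-aryl-2,3-dioxo lactone re-enolises to the aryl-conjugated C3=C4 enol. The closest known reaction type is the Pd-catalysed β-arylation of α-keto ester enolates with aryl bromides (Buchwald–Hartwig-type enolate arylation), here applied to the cyclic α-keto ester. No ring is closed. No new stereocentre is formed, and C5 should be retained because substrate and product are held as enolates, which disfavours a second deprotonation at C5, while the in-plane C5–O bond is poorly aligned for E1cB ring opening. The step needs C- over O-arylation and mono-arylation, which the bulky electron-rich phosphine (fast C–C reductive elimination) and the lower nucleophilicity of the hindered, aryl-conjugated product enolate should secure. β-Hydride elimination towards C5 would give a strained furan-2,3-dione and a Heck reaction at the trisubstituted prenyl alkene is slow, so neither should compete.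

Step 8
Reactants: 15 (5R)-3-hydroxy-5-[3-(3-methylbut-2-en-1-yl)-4-(triisopropylsilyloxy)benzyl]-4-[4-(triisopropylsilyloxy)phenyl]furan-2(5H)-one
Product: 16 (5R)-3-hydroxy-5-[4-hydroxy-3-(3-methylbut-2-en-1-yl)benzyl]-4-(4-hydroxyphenyl)furan-2(5H)-one (target)
Conditions: TBAF, AcOH, THF, 0 °C → rt
Reagents that add atoms: none
Why: Fluoride-mediated cleavage of both aryl silyl ethers, buffered with acetic acid, avoids the strong acid that would cyclise the free phenol onto the prenyl group and does not touch C5.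

Compound list
1 | 4-bromophenol | Oc1ccc(Br)cc1 | starting material
2 | prenyl bromide (1-bromo-3-methylbut-2-ene) | CC(C)=CCBr | starting material
3 | 4-bromo-2-(3-methylbut-2-en-1-yl)phenol | CC(C)=CCc1cc(Br)ccc1O | intermediate
4 | [4-bromo-2-(3-methylbut-2-en-1-yl)phenoxy]triisopropylsilane | CC(C)=CCc1cc(Br)ccc1O[Si](C(C)C)(C(C)C)C(C)C | intermediate
5 | (R)-epichlorohydrin | ClC[C@H]1CO1 | starting material
6 | [3-(3-methylbut-2-en-1-yl)-4-(triisopropylsilyloxy)phenyl]magnesium bromide (not isolated) | CC(C)=CCc1cc([Mg]Br)ccc1O[Si](C(C)C)(C(C)C)C(C)C | intermediate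
7 | (2R)-1-chloro-3-[3-(3-methylbut-2-en-1-yl)-4-(triisopropylsilyloxy)phenyl]propan-2-ol | CC(C)=CCc1cc(C[C@@H](O)CCl)ccc1O[Si](C(C)C)(C(C)C)C(C)C | intermediate
8 | (2R)-2-[3-(3-methylbut-2-en-1-yl)-4-(triisopropylsilyloxy)benzyl]oxirane | CC(C)=CCc1cc(C[C@@H]2CO2)ccc1O[Si](C(C)C)(C(C)C)C(C)C | intermediate
9 | 1,3-dithiane-2-carboxylic acid | OC(=O)C1SCCCS1 | starting material
10 | dilithiated 1,3-dithiane-2-carboxylate, C2-lithio lithium carboxylate (not isolated) | [Li]OC(=O)C1([Li])SCCCS1 | intermediate
11 | 2-{(2R)-2-hydroxy-3-[3-(3-methylbut-2-en-1-yl)-4-(triisopropylsilyloxy)phenyl]propyl}-1,3-dithiane-2-carboxylic acid (not isolated) | CC(C)=CCc1cc(C[C@@H](O)CC2(SCCCS2)C(=O)O)ccc1O[Si](C(C)C)(C(C)C)C(C)C | intermediate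
12 | (3R)-3-[3-(3-methylbut-2-en-1-yl)-4-(triisopropylsilyloxy)benzyl]-2-oxa-6,10-dithiaspiro[4.5]decan-1-one | CC(C)=CCc1cc(C[C@H]2OC(=O)C3(SCCCS3)C2)ccc1O[Si](C(C)C)(C(C)C)C(C)C | intermediate
13 | (5R)-3-hydroxy-5-[3-(3-methylbut-2-en-1-yl)-4-(triisopropylsilyloxy)benzyl]furan-2(5H)-one | CC(C)=CCc1cc(C[C@H]2OC(=O)C(O)=C2)ccc1O[Si](C(C)C)(C(C)C)C(C)C | intermediate
14 | (4-bromophenoxy)triisopropylsilane | CC(C)[Si](Oc1ccc(Br)cc1)(C(C)C)C(C)C | starting material
15 | (5R)-3-hydroxy-5-[3-(3-methylbut-2-en-1-yl)-4-(triisopropylsilyloxy)benzyl]-4-[4-(triisopropylsilyloxy)phenyl]furan-2(5H)-one | CC(C)=CCc1cc(C[C@H]2OC(=O)C(O)=C2c2ccc(O[Si](C(C)C)(C(C)C)C(C)C)cc2)ccc1O[Si](C(C)C)(C(C)C)C(C)C | intermediate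
16 | (5R)-3-hydroxy-5-[4-hydroxy-3-(3-methylbut-2-en-1-yl)benzyl]-4-(4-hydroxyphenyl)furan-2(5H)-one | CC(C)=CCc1cc(C[C@H]2OC(=O)C(O)=C2c2ccc(O)cc2)ccc1O | target

Total step count: 8. Longest linear sequence: 8 steps (1 → 3 → 4 → 7 → 8 → 12 → 13 → 15 → 16); 14 enters at step 7.

Steps most likely to fail

Step 7. The configuration at C5 may erode under hot phosphate (γ-deprotonation or reversible ring opening of the enolate), and the chelating 2-oxido-enoate may slow transmetalation or lead to O-arylation. Fallback (Suzuki–Miyaura polarity reversal at lower temperature): setting out from 13, the enol would be brominated at C4 with NBS (THF, −78 °C, where the enol should react far faster than the prenyl alkene) to give (5R)-4-bromo-3-hydroxy-5-[3-(3-methylbut-2-en-1-yl)-4-(triisopropylsilyloxy)benzyl]furan-2(5H)-one F1. Silylation of O3 (TBSCl, imidazole, DMF) would give the 3-(tert-butyldimethylsilyloxy)-4-bromo butenolide F2. Coupling with [4-(tert-butyldimethylsilyloxy)phenyl]boronic acid (Pd(dppf)Cl2, K3PO4, dioxane/H2O, 60 °C) would give the tris-silylated 4-aryl butenolide F3. TBAF/AcOH in THF would then remove all three silyl groups, and the fallback comes back to the route at 16.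

Step 5. The hindered, charge-delocalised dianion may open the epoxide too slowly, so that base-induced isomerisation of the epoxide to an allylic alcohol or decomposition of the dianion takes over. Fallback (the two carbons introduced one at a time): setting out from 8, opening with 2-lithio-1,3-dithiane (1,3-dithiane, n-BuLi, THF, −30 → 0 °C) would give (2R)-1-(1,3-dithian-2-yl)-3-[3-(3-methylbut-2-en-1-yl)-4-(triisopropylsilyloxy)phenyl]propan-2-ol F4. Its alkoxide/C2-lithio dianion (n-BuLi, 2.2 equiv, THF, −20 °C) would be carboxylated with CO2, acidified to hydroxy acid 11 and lactonised (PPTS, toluene), and the fallback comes back to the route at 12.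

Step 6. S-Methylation of the electron-poor dithioketal may stall, and the liberated enol may be O-methylated or the unmasked keto lactone may self-condense (aldol) during the long reaction. Fallback (no dithiane; the C3 oxygen is introduced by enolate oxidation): setting out from 8, opening with dilithioacetate (AcOH, 2 LDA, THF/DMPU) would give (4S)-4-hydroxy-5-[3-(3-methylbut-2-en-1-yl)-4-(triisopropylsilyloxy)phenyl]pentanoic acid F5. Lactonisation (PPTS, toluene, 60 °C) would give (5S)-5-[3-(3-methylbut-2-en-1-yl)-4-(triisopropylsilyloxy)benzyl]dihydrofuran-2(3H)-one F6. Hydroxylation of its lithium enolate (LiHMDS, THF, −78 °C; 2-(phenylsulfonyl)-3-phenyloxaziridine) would give the (5R)-3-hydroxy lactone F7 as a mixture of C3 epimers, both usable. Dess–Martin oxidation (CH2Cl2, NaHCO3) would give the keto lactone, which enolises, and the fallback comes back to the route at 13.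

Further compounds
F1 | step 7 | (5R)-4-bromo-3-hydroxy-5-[3-(3-methylbut-2-en-1-yl)-4-(triisopropylsilyloxy)benzyl]furan-2(5H)-one | CC(C)=CCc1cc(C[C@H]2OC(=O)C(O)=C2Br)ccc1O[Si](C(C)C)(C(C)C)C(C)C
F2 | step 7 | (5R)-4-bromo-3-(tert-butyldimethylsilyloxy)-5-[3-(3-methylbut-2-en-1-yl)-4-(triisopropylsilyloxy)benzyl]furan-2(5H)-one | CC(C)=CCc1cc(C[C@H]2OC(=O)C(O[Si](C)(C)C(C)(C)C)=C2Br)ccc1O[Si](C(C)C)(C(C)C)C(C)C
F3 | step 7 | (5R)-3-(tert-butyldimethylsilyloxy)-4-[4-(tert-butyldimethylsilyloxy)phenyl]-5-[3-(3-methylbut-2-en-1-yl)-4-(triisopropylsilyloxy)benzyl]furan-2(5H)-one | CC(C)=CCc1cc(C[C@H]2OC(=O)C(O[Si](C)(C)C(C)(C)C)=C2c2ccc(O[Si](C)(C)C(C)(C)C)cc2)ccc1O[Si](C(C)C)(C(C)C)C(C)C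
F4 | step 5 | (2R)-1-(1,3-dithian-2-yl)-3-[3-(3-methylbut-2-en-1-yl)-4-(triisopropylsilyloxy)phenyl]propan-2-ol | CC(C)=CCc1cc(C[C@@H](O)CC2SCCCS2)ccc1O[Si](C(C)C)(C(C)C)C(C)C
F5 | step 6 | (4S)-4-hydroxy-5-[3-(3-methylbut-2-en-1-yl)-4-(triisopropylsilyloxy)phenyl]pentanoic acid | CC(C)=CCc1cc(C[C@@H](O)CCC(=O)O)ccc1O[Si](C(C)C)(C(C)C)C(C)C
F6 | step 6 | (5S)-5-[3-(3-methylbut-2-en-1-yl)-4-(triisopropylsilyloxy)benzyl]dihydrofuran-2(3H)-one | CC(C)=CCc1cc(C[C@H]2OC(=O)CC2)ccc1O[Si](C(C)C)(C(C)C)C(C)C
F7 | step 6 | (5R)-3-hydroxy-5-[3-(3-methylbut-2-en-1-yl)-4-(triisopropylsilyloxy)benzyl]dihydrofuran-2(3H)-one (C3 epimers) | CC(C)=CCc1cc(C[C@H]2OC(=O)C(O)C2)ccc1O[Si](C(C)C)(C(C)C)C(C)C
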